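The partner is the charge I watch first in this flask, ahead of the solid substrate.

the same everywhere: solid substrate 0.12 M
- east: partner 0.096 M; run made earlier
- south-east: partner 0.22 M; run made earlier
- flask: partner 0.144 M; time 4.0 h

| run | time / h | target / % | dissolved substrate / % |
|---|---|---|---|
| east | 0.417 | 5 | 30 |
| east | 0.667 | 5 | 40 |
| east | 1.33 | 7 | 59 |
| east | 2.50 | 10 | 70 |
| east | 5.00 | 8 | 71 |
| south-east | 1.00 | 16 | 47 |
| south-east | 2.00 | 15 | 66 |
| south-east | 3.00 | 14 | 68 |
| south-east | 4.00 | 15 | 70 |
| south-east | 5.00 | 14 | 70 |

(each reading ± 1.5 percentage points)

* amount of target at 4.0 h, in percent of the solid substrate charged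
* concentration of dissolved substrate in solution at 4.0 h, in percent of saturation

- solid, in amounts per volume of the solution: solid substrate
- steps that have been proposed: solid substrate <-> dissolved substrate; dissolved substrate + partner -> target; partner -> side product; target <-> isomer of the product; partner -> decomposed reagent
- at the start none of the solid substrate is in solution
- dissolved substrate means what is dissolved; the solid is not counted in it

Does more time bring more target? In the south-east run target reads 16% at 1.00 h and 14% at 5.00 h, level within the scatter, while dissolved substrate climbs from 47% to 70%. Control has changed hands early in that run, so I take the partner as the limiting reagent, even at 1.83 equivalents.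

What, then, does a charge of partner buy? The level south-east readings give 0.0791 for the return, [target] on the plateau divided by [partner] as charged. The last two east readings give 0.112, with more scatter.

Is the flask level at 4.0 h? East target reads 10% at 2.50 h and 8% at 5.00 h, and east dissolved substrate reads 70% and 71% at those times, so I expect it to be. The two returns then put target in the flask between 9.49% and 13.5%.

The forecast says 11.6% of target and 99.5% of saturation: “By 4 h the flask should be on its plateau.” Its figure for target lies inside my span, and both rest on the same two runs.

The flask gives 10.4% of target and 99.7% of saturation.

    solid substrate ⇌ dissolved substrate, rate k1*(cs1 - [dissolved substrate]) while solid is left; crystals form when [dissolved substrate] > cs1 (solubility = 0.0850 M, k = 0.0269 min⁻¹)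
    dissolved substrate + partner → target (k = 0.183 M⁻¹ min⁻¹)
    partner → side product (k = 0.0125 min⁻¹)
    target ⇌ isomer of the product (K = 0.500, k = 0.00734 min⁻¹)
    partner → decomposed reagent (k = 0.0233 min⁻¹)

The return of this flask is 0.0864, above the 0.0791 read from the south-east run and below the 0.112 read from the east run, with partner at 0% at 4.00 h. The neighbouring flask holds 0.20 M of solid substrate and the same partner, which makes 0.720 equiv. Carrying the return over gives 6.22% of its larger charge. That neighbouring flask gives 6.22%, with partner at 0% and solid substrate at 48.4%.

(The earlier runs and the new flask are simulated for substances that don't exist.)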